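**Retrosynthetic overview**
- Target 16 comes from the tris-MOM pyrone 15 by acid removal of the three aryl MOM ethers.
- 15 comes from the Z-enol ester 14 by closing the pyrone ring at C3–C4. C3 is the α-carbon of a 3-arylpropanoyl chain whose β-CH2 is the methylene bridge; C4 is the ester carbon of methyl 2-methyl-3-oxopentanoate, whose enol oxygen is already O1 (O1–C2 and O1–C6 are in place before closure).
- 14 comes from acid 10 and keto ester 12 by O-acylation of the chelated enolate.
- 10 comes from phloroglucinol: annulation with acrylic acid to a dihydrocoumarin, Friedel–Crafts acylation, C-prenylation with lactone opening, MOM protection. The benzene ring carries its three carbon substituents on alternate carbons, so only one substitution pattern is possible.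
- Ring order: benzene ring bought; temporary lactone ring formed in step 1 and opened in step 3; pyrone ring last, in step 7.

Key step: step 7

Assumption: the acylation in step 2 is drawn at C6 of the dihydrocoumarin. Acylation at C8 would give the same ring-opened acid in step 3, because opening the lactone makes the two positions equivalent.

**Step 1**
Reactants: 1 phloroglucinol; 2 acrylic acid
Product: 3 5,7-dihydroxy-3,4-dihydro-2H-chromen-2-one
Conditions: Amberlyst-15 (sulfonic acid resin), toluene, reflux, Dean–Stark; 1.0 equiv of 2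
Reagents that add atoms: none
Why: Acid-catalysed Friedel–Crafts-type conjugate addition (hydroarylation) of acrylic acid by the electron-rich ring, then lactonisation onto the ortho hydroxyl with removal of water, is an established route from resorcinol-type phenols to 3,4-dihydrocoumarins.

**Step 2**
Reactants: 3 5,7-dihydroxy-3,4-dihydro-2H-chromen-2-one; 4 2-methylpropanoyl chloride (isobutyryl chloride)
Product: 5 5,7-dihydroxy-6-(2-methylpropanoyl)-3,4-dihydro-2H-chromen-2-one
Conditions: AlCl3 (3.5 equiv), PhNO2–CH2Cl2, 0 → 50 °C; ice/aq. HCl work-up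
Reagents that add atoms: none
Why: Friedel–Crafts acylation of a phloroglucinol-type ring should go to the carbon between the two free hydroxyls; the first acyl group deactivates the ring against a second acylation and the lactone is inert to AlCl3.

**Step 3**
Reactants: 5 5,7-dihydroxy-6-(2-methylpropanoyl)-3,4-dihydro-2H-chromen-2-one; 6 1-bromo-3-methylbut-2-ene (prenyl bromide)
Product: 8 3-[2,4,6-trihydroxy-3-(3-methylbut-2-en-1-yl)-5-(2-methylpropanoyl)phenyl]propanoic acid, via ring-opened trihydroxy acid potassium salt 7 (not isolated)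
Conditions: 10% aq. KOH, 0 °C, 30 min; 6 (1.05 equiv), 0 °C → rt; then 1 M HCl to pH 3 at 0 °C, EtOAc extraction
Reagents that add atoms: potassium hydroxide, [K+].[OH-]
Why: Hydroxide opens the aryl lactone to 7, and the acylphloroglucinol polyanion should then be alkylated in water at its single unsubstituted ring carbon, the classical C-prenylation of acylphloroglucinols; the free 3-arylpropanoic acid does not relactonise in cold dilute acid.

**Step 4**
Reactants: 8 3-[2,4,6-trihydroxy-3-(3-methylbut-2-en-1-yl)-5-(2-methylpropanoyl)phenyl]propanoic acid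
Product: 10 3-[2,4,6-tris(methoxymethoxy)-3-(3-methylbut-2-en-1-yl)-5-(2-methylpropanoyl)phenyl]propanoic acid, via methoxymethyl ester tris-MOM ether 9 (not isolated)
Conditions: NaH (4.2 equiv), DMF, 0 °C; MOMCl (4.5 equiv), 0 °C → rt; then LiOH, THF–H2O, rt; 1 M HCl to pH 4 at 0 °C
Reagents that add atoms: chloromethyl methyl ether, COCCl; lithium hydroxide, [Li+].[OH-]
Why: Williamson O-alkylation of the three phenoxides and the carboxylate by MOMCl, followed by hydroxide cleavage of the labile methoxymethyl ester only, since aryl MOM ethers and the hindered aryl ketone are stable to aqueous LiOH.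

**Step 5**
Reactants: 11 methyl propanoate (two molecules)
Product: 12 methyl 2-methyl-3-oxopentanoate (racemic)
Conditions: NaH (0.5 equiv per ester), THF, reflux; then aq. HCl, 0 °C
Reagents that add atoms: none
Why: Claisen self-condensation, driven by deprotonation of the product at the carbon between its two carbonyls; the new stereocenter is enolisable, so the product is racemic, and it becomes an alkene carbon in step 6.

**Step 6**
Reactants: 10 3-[2,4,6-tris(methoxymethoxy)-3-(3-methylbut-2-en-1-yl)-5-(2-methylpropanoyl)phenyl]propanoic acid; 12 methyl 2-methyl-3-oxopentanoate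
Product: 14 methyl (Z)-2-methyl-3-({3-[2,4,6-tris(methoxymethoxy)-3-(3-methylbut-2-en-1-yl)-5-(2-methylpropanoyl)phenyl]propanoyl}oxy)pent-2-enoate, via acid chloride 13 (not isolated)
Conditions: 10, 1-chloro-N,N,2-trimethylprop-1-en-1-amine, CH2Cl2, 0 °C, used at once; second flask: 12 (1.3 equiv), NaH (1.2 equiv), Et2O–toluene, 0 °C; add 13, –20 → 0 °C; chromatography on Et3N-deactivated silica
Reagents that add atoms: none
Why: O-acylation of the sodium chelate of an α-substituted β-keto ester by an acid chloride made under neutral conditions; the chelate should hold the enolate oxygen syn to the ester, so the acyloxy group ends cis to CO2Me (Z), as in Z-selective enol phosphate and sulfonate formation from chelated enolates, and the α-methyl group disfavours C-acylation, which would create a quaternary carbon.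

**Step 7**
Reactants: 14 methyl (Z)-2-methyl-3-({3-[2,4,6-tris(methoxymethoxy)-3-(3-methylbut-2-en-1-yl)-5-(2-methylpropanoyl)phenyl]propanoyl}oxy)pent-2-enoate
Product: 15 6-ethyl-4-hydroxy-5-methyl-3-{[2,4,6-tris(methoxymethoxy)-3-(3-methylbut-2-en-1-yl)-5-(2-methylpropanoyl)phenyl]methyl}-2H-pyran-2-one
Conditions: LiN(SiMe3)2 (3 equiv), THF, –78 → 0 °C; AcOH quench, extraction at pH 4
Reagents that add atoms: none
Why: LiN(SiMe3)2 removes a proton from the acyl CH2 (pyrone C3) and the lithium enolate adds to the cis methyl ester carbon (pyrone C4); the tetrahedral intermediate loses methoxide and the pyran-2,4-dione is deprotonated at once to the aromatic 4-oxido-2-pyrone, which makes the closure irreversible. This is a Dieckmann (intramolecular Claisen) condensation of the kind that converts methyl O-acylsalicylates into 4-hydroxycoumarins. The pyrone ring closes at carbon in a 6-exo-trig mode, with O1–C2 and O1–C6 already present in 14. No stereocenter is formed. The step needs deprotonation at the acyl CH2 rather than only at the hindered isobutyryl methine; three equivalents of base cover this, since a ketone enolate has no electrophile within reach and is reprotonated on quench. It also needs the Z geometry set in step 6, and low temperature to limit fragmentation of the enolate to a ketene and cleavage of the enol ester by the released methoxide.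

**Step 8**
Reactants: 15 6-ethyl-4-hydroxy-5-methyl-3-{[2,4,6-tris(methoxymethoxy)-3-(3-methylbut-2-en-1-yl)-5-(2-methylpropanoyl)phenyl]methyl}-2H-pyran-2-one
Product: 16 6-ethyl-4-hydroxy-5-methyl-3-{[2,4,6-trihydroxy-3-(3-methylbut-2-en-1-yl)-5-(2-methylpropanoyl)phenyl]methyl}-2H-pyran-2-one (target)
Conditions: 3 M aq. HCl–MeOH (1:10), rt
Reagents that add atoms: none
Why: Acid-catalysed acetal exchange should remove the three aryl MOM ethers as dimethoxymethane; dilute HCl in methanol at room temperature is the usual way to unmask MOM-protected prenylated acylphloroglucinols, and the 4-hydroxy-2-pyrone is stable to acid.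

**Compound list**
1 | phloroglucinol (benzene-1,3,5-triol) | Oc1cc(O)cc(O)c1 | starting material
2 | acrylic acid | C=CC(=O)O | starting material
3 | 5,7-dihydroxy-3,4-dihydro-2H-chromen-2-one | O=C1CCc2c(O)cc(O)cc2O1 | intermediate
4 | 2-methylpropanoyl chloride | CC(C)C(Cl)=O | starting material
5 | 5,7-dihydroxy-6-(2-methylpropanoyl)-3,4-dihydro-2H-chromen-2-one | O=C1CCc2c(O)c(C(=O)C(C)C)c(O)cc2O1 | intermediate
6 | 1-bromo-3-methylbut-2-ene | CC(C)=CCBr | starting material
7 | 3-[2,4,6-trihydroxy-3-(2-methylpropanoyl)phenyl]propanoic acid (potassium salt in the flask, not isolated) | OC(=O)CCc1c(O)cc(O)c(C(=O)C(C)C)c1O | intermediate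
8 | 3-[2,4,6-trihydroxy-3-(3-methylbut-2-en-1-yl)-5-(2-methylpropanoyl)phenyl]propanoic acid | OC(=O)CCc1c(O)c(CC=C(C)C)c(O)c(C(=O)C(C)C)c1O | intermediate
9 | methoxymethyl 3-[2,4,6-tris(methoxymethoxy)-3-(3-methylbut-2-en-1-yl)-5-(2-methylpropanoyl)phenyl]propanoate (not isolated) | COCOC(=O)CCc1c(OCOC)c(CC=C(C)C)c(OCOC)c(C(=O)C(C)C)c1OCOC | intermediate
10 | 3-[2,4,6-tris(methoxymethoxy)-3-(3-methylbut-2-en-1-yl)-5-(2-methylpropanoyl)phenyl]propanoic acid | OC(=O)CCc1c(OCOC)c(CC=C(C)C)c(OCOC)c(C(=O)C(C)C)c1OCOC | intermediate
11 | methyl propanoate | CCC(=O)OC | starting material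
12 | methyl 2-methyl-3-oxopentanoate (racemic) | CCC(=O)C(C)C(=O)OC | intermediate
13 | 3-[2,4,6-tris(methoxymethoxy)-3-(3-methylbut-2-en-1-yl)-5-(2-methylpropanoyl)phenyl]propanoyl chloride (not isolated) | ClC(=O)CCc1c(OCOC)c(CC=C(C)C)c(OCOC)c(C(=O)C(C)C)c1OCOC | intermediate
14 | methyl (Z)-2-methyl-3-({3-[2,4,6-tris(methoxymethoxy)-3-(3-methylbut-2-en-1-yl)-5-(2-methylpropanoyl)phenyl]propanoyl}oxy)pent-2-enoate | CC/C(OC(=O)CCc1c(OCOC)c(CC=C(C)C)c(OCOC)c(C(=O)C(C)C)c1OCOC)=C(C)/C(=O)OC | intermediate
15 | 6-ethyl-4-hydroxy-5-methyl-3-{[2,4,6-tris(methoxymethoxy)-3-(3-methylbut-2-en-1-yl)-5-(2-methylpropanoyl)phenyl]methyl}-2H-pyran-2-one | CCc1oc(=O)c(Cc2c(OCOC)c(CC=C(C)C)c(OCOC)c(C(=O)C(C)C)c2OCOC)c(O)c1C | intermediate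
16 | 6-ethyl-4-hydroxy-5-methyl-3-{[2,4,6-trihydroxy-3-(3-methylbut-2-en-1-yl)-5-(2-methylpropanoyl)phenyl]methyl}-2H-pyran-2-one | CCc1oc(=O)c(Cc2c(O)c(CC=C(C)C)c(O)c(C(=O)C(C)C)c2O)c(O)c1C | target

**Step count**
Total steps: 8. Longest linear sequence: 7 steps (steps 1, 2, 3, 4, 6, 7, 8 from phloroglucinol); step 5 is a one-step side branch.

**Steps most likely to fail**

1. Step 7 (pyrone closure). The enol-ester enolate may fragment into a ketene and the keto ester enolate, the enol ester may be cleaved by the methoxide set free, or the base may be consumed at the isobutyryl methine so that the acyl CH2 is not deprotonated.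
Fallback, setting out from 1, 4, 6 and 11 and returning at 16: the two halves are joined at the methylene carbon without ester enolate chemistry on the aryl fragment. Phloroglucinol 1 is acylated with 4 (AlCl3, PhNO2) to 2-methyl-1-(2,4,6-trihydroxyphenyl)propan-1-one F1. F1 is C-prenylated with 6 in cold aqueous KOH to 2-methyl-1-[2,4,6-trihydroxy-3-(3-methylbut-2-en-1-yl)phenyl]propan-1-one F2. Separately, the dianion of commercial methyl 3-oxopentanoate (NaH, then n-BuLi, THF, 0 °C) is acylated with 11 to methyl 4-methyl-3,5-dioxoheptanoate F3, which lactonises with DBU in hot toluene to 6-ethyl-4-hydroxy-5-methyl-2H-pyran-2-one F4. F4 and dimethylmethyleneiminium iodide give the Mannich base 3-[(dimethylamino)methyl]-6-ethyl-4-hydroxy-5-methyl-2H-pyran-2-one F5. Warming F5 with F2 in MeCN should eliminate dimethylamine to the 3-methylene pyrandione, which the single free ring carbon of F2 captures, giving 16 with no protecting groups.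

2. Step 6 (Z-enol ester). Acylation may occur at carbon instead of oxygen, the Z geometry may be lost if the enolate is not chelated, an ortho MOM oxygen may attack the acid chloride with relactonisation and loss of a MOM group, or the enol ester may hydrolyse on isolation.
Fallback, setting out from 10 and returning at 15: the enol ester is bypassed and the ring is closed at O1–C2. Acid 10 is esterified (MeI, K2CO3, DMF) to methyl 3-[2,4,6-tris(methoxymethoxy)-3-(3-methylbut-2-en-1-yl)-5-(2-methylpropanoyl)phenyl]propanoate F6. Its lithium enolate (LiN(i-Pr)2, 2.2 equiv, THF, –78 °C) is acylated with propanoyl chloride to methyl 2-{[2,4,6-tris(methoxymethoxy)-3-(3-methylbut-2-en-1-yl)-5-(2-methylpropanoyl)phenyl]methyl}-3-oxopentanoate F7. The dianion of F7 (LiN(i-Pr)2, 2.5 equiv) is acylated at the ketone CH2 with 11 to methyl 2-{[2,4,6-tris(methoxymethoxy)-3-(3-methylbut-2-en-1-yl)-5-(2-methylpropanoyl)phenyl]methyl}-4-methyl-3,5-dioxoheptanoate F8. F8 lactonises with DBU in hot toluene to 15.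

3. Step 3 (C-prenylation). The ambident polyanion may react with poor site selectivity: O-alkylation, or a second alkylation at an already substituted ring carbon with loss of aromaticity.
Fallback, setting out from 5 and returning at 8: the prenyl group is introduced by electrophilic aromatic substitution instead of phenoxide alkylation. Lactone 5 with 2-methylbut-3-en-2-ol and BF3·OEt2 in dioxane at rt should give 5,7-dihydroxy-8-(3-methylbut-2-en-1-yl)-6-(2-methylpropanoyl)-3,4-dihydro-2H-chromen-2-one F9 at the only free ring carbon. Opening of F9 with cold aqueous KOH and acidification to pH 3 then gives 8.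

**Further compounds**
F1 | step 7 | 2-methyl-1-(2,4,6-trihydroxyphenyl)propan-1-one | CC(C)C(=O)c1c(O)cc(O)cc1O
F2 | step 7 | 2-methyl-1-[2,4,6-trihydroxy-3-(3-methylbut-2-en-1-yl)phenyl]propan-1-one | CC(C)C(=O)c1c(O)cc(O)c(CC=C(C)C)c1O
F3 | step 7 | methyl 4-methyl-3,5-dioxoheptanoate | CCC(=O)C(C)C(=O)CC(=O)OC
F4 | step 7 | 6-ethyl-4-hydroxy-5-methyl-2H-pyran-2-one | CCc1oc(=O)cc(O)c1C
F5 | step 7 | 3-[(dimethylamino)methyl]-6-ethyl-4-hydroxy-5-methyl-2H-pyran-2-one | CCc1oc(=O)c(CN(C)C)c(O)c1C
F6 | step 6 | methyl 3-[2,4,6-tris(methoxymethoxy)-3-(3-methylbut-2-en-1-yl)-5-(2-methylpropanoyl)phenyl]propanoate | COC(=O)CCc1c(OCOC)c(CC=C(C)C)c(OCOC)c(C(=O)C(C)C)c1OCOC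
F7 | step 6 | methyl 2-{[2,4,6-tris(methoxymethoxy)-3-(3-methylbut-2-en-1-yl)-5-(2-methylpropanoyl)phenyl]methyl}-3-oxopentanoate (racemic) | CCC(=O)C(Cc1c(OCOC)c(CC=C(C)C)c(OCOC)c(C(=O)C(C)C)c1OCOC)C(=O)OC
F8 | step 6 | methyl 2-{[2,4,6-tris(methoxymethoxy)-3-(3-methylbut-2-en-1-yl)-5-(2-methylpropanoyl)phenyl]methyl}-4-methyl-3,5-dioxoheptanoate (mixture of stereoisomers) | CCC(=O)C(C)C(=O)C(Cc1c(OCOC)c(CC=C(C)C)c(OCOC)c(C(=O)C(C)C)c1OCOC)C(=O)OC
F9 | step 3 | 5,7-dihydroxy-8-(3-methylbut-2-en-1-yl)-6-(2-methylpropanoyl)-3,4-dihydro-2H-chromen-2-one | O=C1CCc2c(O)c(C(=O)C(C)C)c(O)c(CC=C(C)C)c2O1
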